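The cyclohexene is built around the aryl ether instead of being etherified. Cutting the ring at C1–C2 and C3=C4 turns C2(OAr)–C3 into the α-carbon and carbonyl of a vanillin-derived aryloxyacetaldehyde, and C1–C6–C5(=O)–C4–CH3 into an acyclic (E)-ethyl enone that already carries the C7 stereocentre. One amine-catalysed Michael/aldol-condensation annulation should form both ring C–C bonds, set C1 and C2 trans under catalyst control, place the C3=C4(CH3) double bond and deliver C5 as a carbonyl. The feature exploited is the α-methyl-enone retron C5–C4(CH3)=C3 next to the oxygenated C2. The precursors are aldehyde 5 and enone 13.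

Key step: step 9

Remark (numbering): ring C1 = CH bearing the side chain, C2 = CH–OAr, C3 = CH=, C4 = C(CH3)=, C5 = CH–OH, C6 = CH2; C7 = exocyclic CH(CH3), C9 = side-chain C=O. The target is 1R,2R,5S,7S in this numbering. 1,3-Diketones are drawn as one tautomer.
Assumption 1: the α-aryloxy enamine of 5 reacts with the same facial sense as simple alkyl enamines (E-enamine, attack anti to the CPh2OTMS group); if the sense proves opposite, the (R)-catalyst is used in step 9.
Assumption 2: the (R,R)-Me-DuPhos antipode delivers (S)-7; if not, the (S,S)-ligand is used.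

Step 1
Reactants: 1 vanillin; 2 allyl bromide
Product: 3 4-(allyloxy)-3-methoxybenzaldehyde
Conditions: K2CO3, DMF, rt
Reagents that add atoms: none
Why: Williamson ether synthesis, the phenoxide displacing the allylic bromide by SN2.

Step 2
Reactants: 3 4-(allyloxy)-3-methoxybenzaldehyde
Product: 4 2-[4-(allyloxy)-3-methoxyphenyl]-1,3-dioxolane
Conditions: ethylene glycol, p-TsOH (cat.), toluene, Dean–Stark, reflux
Reagents that add atoms: ethylene glycol, OCCO
Why: Acid-catalysed acetalisation with azeotropic water removal masks the aryl aldehyde against the later enamine and Grignard steps.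

Step 3
Reactants: 4 2-[4-(allyloxy)-3-methoxyphenyl]-1,3-dioxolane
Product: 5 [4-(1,3-dioxolan-2-yl)-2-methoxyphenoxy]acetaldehyde
Conditions: OsO4 (2 mol%), NaIO4, 2,6-lutidine, dioxane/H2O, rt
Reagents that add atoms: osmium tetroxide, O=[Os](=O)(=O)=O (delivers the carbonyl oxygen); sodium periodate, [Na+].[O-]I(=O)(=O)=O (re-oxidant and diol cleavage)
Why: Lemieux–Johnson oxidative cleavage of the terminal alkene, run buffered so that the acetal should survive.

Step 4
Reactants: 6 mono-methyl itaconate
Product: 7 (2S)-4-methoxy-2-methyl-4-oxobutanoic acid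
Conditions: H2 (5 bar), [Rh(cod)((R,R)-Me-DuPhos)]BF4 (0.5 mol%), MeOH, rt
Reagents that add atoms: none
Why: Rh–bisphospholane asymmetric hydrogenation of an itaconate half-ester, in which chelation by the ester carbonyl fixes the alkene face and sets C7.

Step 5
Reactants: 7 (2S)-4-methoxy-2-methyl-4-oxobutanoic acid
Product: 9 (4S)-4-methyloxolan-2-one, via methyl (3S)-4-hydroxy-3-methylbutanoate 8 (not isolated)
Conditions: BH3·SMe2, THF, −10 °C → rt; MeOH quench; then p-TsOH (cat.), CH2Cl2, rt
Reagents that add atoms: none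
Why: Chemoselective borane reduction of the carboxylic acid beside the ester, then acid-catalysed lactonisation, neither of which touches C7.

Step 6
Reactants: 9 (4S)-4-methyloxolan-2-one
Product: 10 (3S)-4-hydroxy-N-methoxy-N,3-dimethylbutanamide
Conditions: MeNH(OMe)·HCl, i-PrMgCl (pre-mixed), THF, −20 → 0 °C
Reagents that add atoms: N,O-dimethylhydroxylamine hydrochloride, CNOC.Cl
Why: Weinreb aminolysis of the lactone by the chloromagnesium amide opens the ring at the acyl carbon and frees the C1 hydroxyl.

Step 7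
Reactants: 10 (3S)-4-hydroxy-N-methoxy-N,3-dimethylbutanamide
Product: 11 (3S)-N-methoxy-N,3-dimethyl-4-oxobutanamide
Conditions: Dess–Martin periodinane, NaHCO3, CH2Cl2, 0 °C → rt
Reagents that add atoms: none
Why: Dess–Martin oxidation under buffered, non-basic conditions should keep the α-methyl stereocentre intact.

Step 8
Reactants: 11 (3S)-N-methoxy-N,3-dimethyl-4-oxobutanamide; 12 diethyl (2-oxobutyl)phosphonate
Product: 13 (3S,4E)-N-methoxy-N,3-dimethyl-6-oxooct-4-enamide
Conditions: Ba(OH)2·8H2O, THF/H2O (40:1), rt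
Reagents that add atoms: none
Why: Horner–Wadsworth–Emmons olefination with a β-ketophosphonate under mild barium hydroxide conditions should be E-selective and spare the epimerisable α-centre.

Step 9
Reactants: 5 [4-(1,3-dioxolan-2-yl)-2-methoxyphenoxy]acetaldehyde; 13 (3S,4E)-N-methoxy-N,3-dimethyl-6-oxooct-4-enamide
Product: 15 (3S)-3-{(1R,2R)-2-[4-(1,3-dioxolan-2-yl)-2-methoxyphenoxy]-4-methyl-5-oxocyclohex-3-en-1-yl}-N-methoxy-N-methylbutanamide, via (3S,4R,5R)-5-[4-(1,3-dioxolan-2-yl)-2-methoxyphenoxy]-N-methoxy-N,3-dimethyl-6-oxo-4-(2-oxobutyl)hexanamide 14 (not isolated)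
Conditions: (S)-α,α-diphenylprolinol TMS ether (20 mol%), ethyl 3,4-dihydroxybenzoate (20 mol%), toluene, 4 °C → rt, slow addition of 5 (2 equiv); then Bn2NH·TFA (0.5 equiv), 40 °C
Reagents that add atoms: none
Why: Proposed new method: the amine condenses with 5 to the (E)-enamine, whose C2 adds in a Michael sense to C1 of enone 13 (activated by hydrogen bonding to the catechol co-catalyst) to give keto-aldehyde 14, and Bn2NH·TFA then drives the intramolecular aldol condensation in which the ethyl-ketone carbon C4 attacks the aldehyde carbon C3 and water is lost to put C3=C4 in conjugation with the C5 carbonyl. The closest known reaction type is the diarylprolinol-ether-catalysed Michael addition of aldehydes to vinyl ketones with subsequent aldol condensation to 4-substituted cyclohex-2-enones, together with the syn-selective addition of α-alkoxyacetaldehydes to nitroalkenes; what is new is a β-branched acyclic enone as acceptor. The one ring is closed by a 6-(enolendo)-exo-trig aldol addition, the only feasible mode because every other enol/carbonyl pairing in 14 would give a four-membered ring. C2 is controlled by the catalyst (the CPh2OTMS group shields one enamine face) and C1 by the acyclic synclinal transition state, whose syn adduct maps onto the trans C1/C2 relationship of the ring; C7 is carried in unchanged. The step needs 1,4- over 1,2-addition and cross- over self-reaction of 5 (slow addition of 5, poorly electrophilic ketone carbonyl) and integrity of C7 (the bulky catalyst should not condense with the enone, so no dienamine forms); any epimerisation at the γ-carbon C2 of 15 should drain towards the same trans-diequatorial isomer.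

Step 10
Reactants: 15 (3S)-3-{(1R,2R)-2-[4-(1,3-dioxolan-2-yl)-2-methoxyphenoxy]-4-methyl-5-oxocyclohex-3-en-1-yl}-N-methoxy-N-methylbutanamide
Product: 16 (3S)-3-{(1R,2R,5S)-2-[4-(1,3-dioxolan-2-yl)-2-methoxyphenoxy]-5-hydroxy-4-methylcyclohex-3-en-1-yl}-N-methoxy-N-methylbutanamide
Conditions: (R)-Me-CBS (0.2 equiv), catecholborane, toluene, −78 → −40 °C
Reagents that add atoms: none
Why: Corey–Bakshi–Shibata reduction, with the α-methyl alkenyl arm as the large group, should deliver hydride under reagent control to the face that gives the 5S carbinol cis to the C2 aryl ether, while the Weinreb amide and acetal stay untouched at low temperature.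

Step 11
Reactants: 16 (3S)-3-{(1R,2R,5S)-2-[4-(1,3-dioxolan-2-yl)-2-methoxyphenoxy]-5-hydroxy-4-methylcyclohex-3-en-1-yl}-N-methoxy-N-methylbutanamide; 17 2-methylprop-1-enylmagnesium bromide
Product: 19 4-({(1R,4S,6R)-4-hydroxy-3-methyl-6-[(2S)-6-methyl-4-oxohept-5-en-2-yl]cyclohex-2-en-1-yl}oxy)-3-methoxybenzaldehyde, via (6S)-6-{(1R,2R,5S)-2-[4-(1,3-dioxolan-2-yl)-2-methoxyphenoxy]-5-hydroxy-4-methylcyclohex-3-en-1-yl}-2-methylhept-2-en-4-one 18 (not isolated)
Conditions: 17 (3.5 equiv), THF, 0 °C; then 1 M aq. HCl, THF, 0 °C → rt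
Reagents that add atoms: water, O
Why: Weinreb ketone synthesis, in which the magnesium chelate stops at mono-addition and the C5 alkoxide is inert, followed by acetal hydrolysis of the electron-rich benzaldehyde acetal in the acidic work-up.

Step 12
Reactants: 20 dehydrozingerone; 21 acetyl chloride
Product: 23 feruloylacetone, (5E)-6-(4-hydroxy-3-methoxyphenyl)hex-5-ene-2,4-dione, via 4-[(1E)-3,5-dioxohex-1-en-1-yl]-2-methoxyphenyl acetate 22 (not isolated)
Conditions: 21 (2.2 equiv), MgBr2·OEt2, i-Pr2NEt, CH2Cl2, rt; then K2CO3 (cat.), MeOH, 0 °C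
Reagents that add atoms: none
Why: Claisen-type C-acylation of the methyl ketone by soft enolisation (magnesium enolate, the product diketonate resisting further acylation), with the unavoidable aryl acetate removed by methanolysis.

Step 13
Reactants: 19 4-({(1R,4S,6R)-4-hydroxy-3-methyl-6-[(2S)-6-methyl-4-oxohept-5-en-2-yl]cyclohex-2-en-1-yl}oxy)-3-methoxybenzaldehyde; 23 feruloylacetone
Product: 26 bisabolocurcumin ether, via feruloylacetone dibutoxyboron chelate 24 (not isolated), via curcuminoid dibutoxyboron chelate 25 (not isolated)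
Conditions: B2O3, B(On-Bu)3, EtOAc, 70 °C; n-BuNH2 (0.3 equiv), 70 °C; then 10% aq. AcOH, 40 °C
Reagents that add atoms: none
Why: Boron-templated aldol condensation, in which chelation blocks the central diketone carbon against Knoevenagel reaction and directs the terminal methyl onto the aryl aldehyde to give the E-alkene.

Compound list
1 | vanillin (4-hydroxy-3-methoxybenzaldehyde) | COc1cc(C=O)ccc1O | starting material
2 | allyl bromide | C=CCBr | starting material
3 | 4-(allyloxy)-3-methoxybenzaldehyde | COc1cc(C=O)ccc1OCC=C | intermediate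
4 | 2-[4-(allyloxy)-3-methoxyphenyl]-1,3-dioxolane | COc1cc(C2OCCO2)ccc1OCC=C | intermediate
5 | [4-(1,3-dioxolan-2-yl)-2-methoxyphenoxy]acetaldehyde | COc1cc(C2OCCO2)ccc1OCC=O | intermediate
6 | mono-methyl itaconate (4-methoxy-2-methylidene-4-oxobutanoic acid) | C=C(CC(=O)OC)C(=O)O | starting material
7 | (2S)-4-methoxy-2-methyl-4-oxobutanoic acid | OC(=O)[C@@H](C)CC(=O)OC | intermediate
8 | methyl (3S)-4-hydroxy-3-methylbutanoate | OC[C@@H](C)CC(=O)OC | intermediate (not isolated)
9 | (4S)-4-methyloxolan-2-one | O=C1C[C@H](C)CO1 | intermediate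
10 | (3S)-4-hydroxy-N-methoxy-N,3-dimethylbutanamide | OC[C@@H](C)CC(=O)N(C)OC | intermediate
11 | (3S)-N-methoxy-N,3-dimethyl-4-oxobutanamide | O=C[C@@H](C)CC(=O)N(C)OC | intermediate
12 | diethyl (2-oxobutyl)phosphonate | CCC(=O)CP(=O)(OCC)OCC | starting material
13 | (3S,4E)-N-methoxy-N,3-dimethyl-6-oxooct-4-enamide | CCC(=O)/C=C/[C@@H](C)CC(=O)N(C)OC | intermediate
14 | (3S,4R,5R)-5-[4-(1,3-dioxolan-2-yl)-2-methoxyphenoxy]-N-methoxy-N,3-dimethyl-6-oxo-4-(2-oxobutyl)hexanamide | O=C[C@H](Oc1ccc(C2OCCO2)cc1OC)[C@H](CC(=O)CC)[C@@H](C)CC(=O)N(C)OC | intermediate (not isolated)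
15 | (3S)-3-{(1R,2R)-2-[4-(1,3-dioxolan-2-yl)-2-methoxyphenoxy]-4-methyl-5-oxocyclohex-3-en-1-yl}-N-methoxy-N-methylbutanamide | COc1cc(C2OCCO2)ccc1O[C@H]3C=C(C)C(=O)C[C@@H]3[C@@H](C)CC(=O)N(C)OC | intermediate
16 | (3S)-3-{(1R,2R,5S)-2-[4-(1,3-dioxolan-2-yl)-2-methoxyphenoxy]-5-hydroxy-4-methylcyclohex-3-en-1-yl}-N-methoxy-N-methylbutanamide | COc1cc(C2OCCO2)ccc1O[C@H]3C=C(C)[C@@H](O)C[C@@H]3[C@@H](C)CC(=O)N(C)OC | intermediate
17 | 2-methylprop-1-enylmagnesium bromide | CC(C)=C[Mg]Br | starting material
18 | (6S)-6-{(1R,2R,5S)-2-[4-(1,3-dioxolan-2-yl)-2-methoxyphenoxy]-5-hydroxy-4-methylcyclohex-3-en-1-yl}-2-methylhept-2-en-4-one | COc1cc(C2OCCO2)ccc1O[C@H]3C=C(C)[C@@H](O)C[C@@H]3[C@@H](C)CC(=O)C=C(C)C | intermediate (not isolated)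
19 | 4-({(1R,4S,6R)-4-hydroxy-3-methyl-6-[(2S)-6-methyl-4-oxohept-5-en-2-yl]cyclohex-2-en-1-yl}oxy)-3-methoxybenzaldehyde | COc1cc(C=O)ccc1O[C@H]2C=C(C)[C@@H](O)C[C@@H]2[C@@H](C)CC(=O)C=C(C)C | intermediate
20 | dehydrozingerone, (3E)-4-(4-hydroxy-3-methoxyphenyl)but-3-en-2-one | COc1cc(/C=C/C(C)=O)ccc1O | starting material
21 | acetyl chloride | CC(=O)Cl | starting material
22 | 4-[(1E)-3,5-dioxohex-1-en-1-yl]-2-methoxyphenyl acetate | COc1cc(/C=C/C(=O)CC(C)=O)ccc1OC(C)=O | intermediate (not isolated)
23 | feruloylacetone, (5E)-6-(4-hydroxy-3-methoxyphenyl)hex-5-ene-2,4-dione | COc1cc(/C=C/C(=O)CC(C)=O)ccc1O | intermediate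
24 | dibutoxyboron chelate of feruloylacetone | CCCCO[B-]1(OCCCC)OC(C)=CC(/C=C/c2ccc(O)c(OC)c2)=[O+]1 | intermediate (not isolated)
25 | dibutoxyboron chelate of the curcuminoid | CCCCO[B-]1(OCCCC)OC(/C=C/c2ccc(O[C@H]3C=C(C)[C@@H](O)C[C@@H]3[C@@H](C)CC(=O)C=C(C)C)c(OC)c2)=CC(/C=C/c4ccc(O)c(OC)c4)=[O+]1 | intermediate (not isolated)
26 | bisabolocurcumin ether | COc1cc(/C=C/C(=O)/C=C(O)/C=C/c2ccc(O[C@H]3C=C(C)[C@@H](O)C[C@@H]3[C@@H](C)CC(=O)C=C(C)C)c(OC)c2)ccc1O | target

Total step count: 13.
Longest linear sequence: 9 steps (6 → 7 → 9 → 10 → 11 → 13 → 15 → 16 → 19 → 26).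

Steps most likely to fail

1. Step 9 (Proposed new method). The enamine of 5 may add too slowly to the β-branched enone, so that self-aldolisation of 5 and catalyst deactivation take over, or the syn/anti control may erode. The fallback uses known chemistry, sets out from aldehyde 11 and returns at cyclohexenone 15. Knoevenagel condensation of 11 with methyl 3-oxopentanoate (piperidinium acetate, CH2Cl2, 0 °C) would give the doubly activated alkylidene β-keto ester F1. Its enamine Michael addition with 5 under the same amine catalyst, followed by Bn2NH·TFA-mediated aldol condensation through the ethyl CH2, would give the ring β-keto ester F2. Saponification and decarboxylation (LiOH, THF/H2O; then AcOH, 50 °C) would return 15. Alkylidene 1,3-dicarbonyl compounds are an established acceptor class for aldehyde enamines.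

2. Step 10. Facial selectivity may be poor because reagent control opposes the ring's own preference for axial hydride attack, which leads to the C5 epimer. The fallback sets out from 15 and returns at 16. Luche reduction (NaBH4, CeCl3·7H2O, MeOH, −78 °C) should follow the substrate bias to the C5-epimeric alcohol F3. Mitsunobu inversion (4-nitrobenzoic acid, PPh3, DIAD, THF, 0 °C) would give the inverted 4-nitrobenzoate F4, and methanolysis (K2CO3, MeOH) would give 16.

3. Step 13. Competing condensation or amine conjugate addition at the side-chain enone, and borate-assisted ionisation of the allylic alcohol, may erode the condensation on the fully functionalised aldehyde. The fallback sets out from 16 and returns at 26, running the condensation before the enone exists. Acetal hydrolysis (PPTS, acetone/H2O, rt) would give the aldehyde Weinreb amide F5. The boron-templated condensation with 23 under the conditions of step 13 would give the curcuminoid Weinreb amide F6. Deprotonation of the hydroxyl, phenol and diketone with i-PrMgCl (3 equiv, THF, −20 °C), then Grignard reagent 17 (0 °C) and mild acidic work-up, should convert the amide into the enone of 26 while the diketonate is protected as its magnesium salt.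

Further compounds
F1 | step 9 | methyl (4S)-6-[methoxy(methyl)amino]-4-methyl-6-oxo-2-propanoylhex-2-enoate (E/Z mixture) | CCC(=O)C(=C[C@@H](C)CC(=O)N(C)OC)C(=O)OC
F2 | step 9 | 6-methoxycarbonyl derivative of enone 15 (ester carbon α to the ring ketone, epimeric mixture) | COc1cc(C2OCCO2)ccc1O[C@H]3C=C(C)C(=O)C(C(=O)OC)[C@@H]3[C@@H](C)CC(=O)N(C)OC
F3 | step 10 | (3S)-3-{(1R,2R,5R)-2-[4-(1,3-dioxolan-2-yl)-2-methoxyphenoxy]-5-hydroxy-4-methylcyclohex-3-en-1-yl}-N-methoxy-N-methylbutanamide | COc1cc(C2OCCO2)ccc1O[C@H]3C=C(C)[C@H](O)C[C@@H]3[C@@H](C)CC(=O)N(C)OC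
F4 | step 10 | 4-nitrobenzoate ester of alcohol 16 | COc1cc(C2OCCO2)ccc1O[C@H]3C=C(C)[C@@H](OC(=O)c4ccc(cc4)[N+](=O)[O-])C[C@@H]3[C@@H](C)CC(=O)N(C)OC
F5 | step 13 | (3S)-3-[(1R,2R,5S)-2-(4-formyl-2-methoxyphenoxy)-5-hydroxy-4-methylcyclohex-3-en-1-yl]-N-methoxy-N-methylbutanamide | COc1cc(C=O)ccc1O[C@H]2C=C(C)[C@@H](O)C[C@@H]2[C@@H](C)CC(=O)N(C)OC
F6 | step 13 | curcuminoid Weinreb amide (26 with C(=O)N(OMe)Me in place of the 2-methylprop-1-enyl ketone) | COc1cc(/C=C/C(=O)/C=C(O)/C=C/c2ccc(O[C@H]3C=C(C)[C@@H](O)C[C@@H]3[C@@H](C)CC(=O)N(C)OC)c(OC)c2)ccc1O
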